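The data were generated by integration for an exercise; scatter was added.

Early on, the maple flask moves fast and then slows: by 2.50 h the starting material stands at 63.0% and the target at 33.8%, and from there to 50.0 h the first loses 19 percentage points and the second 20 points.

| setting | maple | elm | flask |
|---|---|---|---|
| starting material | 0.10 M | 0.10 M | 0.10 M |
| partner | 0.050 M | 0.034 M | 0.0500 M |
| second substrate | 0.20 M | 0.20 M | 0.200 M |
| third substrate | 0.020 M | 0.020 M | 0.0200 M |
| remark | the very flask that is asked about, followed so far | run made earlier |  |
| time |  |  | 2.0 d |

| run | time / h | target / % | starting material / % |
|---|---|---|---|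
| maple | 2.50 | 33.8 | 63.0 |
| maple | 8.00 | 29.7 | 59.1 |
| maple | 15.0 | 25.9 | 55.6 |
| maple | 20.0 | 23.6 | 52.6 |
| maple | 30.0 | 19.8 | 49.0 |
| maple | 40.0 | 16.6 | 46.3 |
| maple | 50.0 | 13.9 | 43.6 |
| elm | 1.33 | 22.3 | 76.4 |
| elm | 4.00 | 20.9 | 74.5 |
| elm | 8.00 | 19.0 | 72.2 |
| elm | 10.0 | 18.2 | 71.5 |
| elm | 15.0 | 16.4 | 69.3 |
| elm | 20.0 | 14.3 | 67.4 |
| elm | 25.0 | 13.0 | 65.7 |

(each reading ± 0.3 percentage points)

- percent here means starting material units held: one side product counts as two
- target taken out counts as made
- on the list of suspects stand: starting material + partner -> target; second substrate + partner -> second product; third substrate + partner -> third product; starting material + target -> side product; second substrate -> decomposition product; partner -> decomposed reagent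
- additions bring no volume worth counting

- north: at 2.0 d take out 90% of the target then present, then wait 25 h
- east: at 2.0 d add partner, 50.0% of the amount charged, then wait 25 h
- south-west: at 2.0 d add starting material, 50.0% of the amount charged, then wait 25 h
- south-east: change nothing and wait 25 h more

* target, in percent of the starting material first charged, at 2.0 d
* what to do for the largest gain in target; "none" if nothing gains more than 2 percentage points (north / east / south-west / south-east / none)
* target present, with what was taken out counted in, in percent of the starting material first charged, after east
* target present, with what was taken out counted in, in percent of the starting material first charged, after south-east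

I keep a ledger of the partner, the limiting reagent, charged at 0.0500 M against 0.10 M of starting material, and I count it in percent of the starting material charged. Write A for starting material and P for target. Each partner that makes target lowers A and raises P, so it lowers A − P by two, whereas starting material + target → side product takes one of each and leaves A − P alone. So I carry the gap G, starting material minus target, here the mean of the first and last maple readings. It reads 29 points and then 30 points, with 0.3 points of scatter on each reading, so I see no target still being made. The books then stand, with T the target ever made and R the partner booked elsewhere:

G = 29 points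
T = (100 − G)/2 = 35.3%
R = 50.0% − T = 14.7%

The elm run books the same way, with G = 53 points and T = 23.3% of 34.0% charged.

With G fixed, the loss of target goes as P(P + G), so ln(A/P) climbs a straight line:

s = 0.0110 h⁻¹
A/P at 2.0 d = 3.07
P = G/(A/P − 1) = 14.2%

East brings 25.0% of fresh partner and the other options bring none, so I choose east.

The forecast, resting on “SM − target ≈ 29.5 constant”, gives 14.4% where I give 14.2%; it also chooses east, with 29% after it and 9.8% after waiting.

The flask gives 14.9%, best east with a gain of 13 points, 27.5% after east and 10.4% after waiting.

    starting material + partner → target (k = 0.00870 L mol⁻¹ s⁻¹)
    second substrate + partner → second product (k = 1.10 × 10⁻⁴ L mol⁻¹ s⁻¹)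
    third substrate + partner → third product (k = 0.0220 L mol⁻¹ s⁻¹)
    starting material + target → side product (k = 9.60 × 10⁻⁵ L mol⁻¹ s⁻¹)
    second substrate → decomposition product (k = 9.00 × 10⁻⁸ s⁻¹)
    partner → decomposed reagent (k = 3.10 × 10⁻⁶ s⁻¹)

At 48.0 h the partner stands at 0%, and third product, second product and decomposed reagent together hold 14.6% beside my R of 14.7%. The neighbour with 0.12 M of partner has G = −84 points at 48.0 h, so the same line gives it T = 92.2%. The maple flask is not at rest at 2.0 d: by 480 h its target falls from 14.9% to 0.125%, its side product rises from 40.9% to 70.5%, and its starting material stands at 29.4%, which leaves a gap of 29 points beside the 29 points read from the maple run.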